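The first choice is to follow c(complex with two exchanged) in lifetimes, not in equivalents.

| setting | ochre | teal | west | south | north |
|---|---|---|---|---|---|
| starting complex | 0.25 M | 0.25 M | 0.25 M | 0.25 M | 0.25 M |
| incoming ligand | 0.28 equiv | 3.1 equiv | 1.50 equiv | 4.00 equiv | 0.500 equiv |
| leaving ligand | 1 equiv | 1 equiv | 1.00 equiv | 1.00 equiv | 1.00 equiv |
| remark | run made earlier | run made earlier |  |  |  |
| time |  |  | 3.0 h | 3.0 h | 3.0 h |

| run | time / min | complex with two exchanged / % |
|---|---|---|
| ochre | 8.00 | 0.9 |
| ochre | 12.0 | 2.2 |
| ochre | 15.0 | 2.1 |
| ochre | 25.0 | 0.6 |
| ochre | 40.0 | 0.1 |
| ochre | 60.0 | 0 |
| ochre | 90.0 | 0.5 |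
| teal | 5.00 | 17.1 |
| teal | 15.0 | 4.4 |
| teal | 25.0 | 1.6 |
| teal | 40.0 | 0.2 |
| teal | 50.0 | 0 |
| teal | 80.0 | 0 |
| teal | 90.0 | 0.5 |

(scatter of a reading: 1 percentage point)

- the earlier runs were read with a standard deviation of 1 percentage point

* which of these holds the largest part of the starting complex at the end of west (complex with one exchanged / complex with four exchanged / complex with two exchanged / complex with three exchanged / starting complex)
* which of these holds the largest part of the starting complex at the end of south (complex with one exchanged / complex with four exchanged / complex with two exchanged / complex with three exchanged / starting complex)
* which of these holds the largest part of the starting complex at the end of north (complex with one exchanged / complex with four exchanged / complex with two exchanged / complex with three exchanged / starting complex)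
* complex with two exchanged at the end of north, in percent of the starting complex charged

Turned round, the question about north runs like this: to hold a readable amount of complex with two exchanged at its end, that transient intermediate must have a lifetime of the order of the time, a loss rate near 0.00556 min⁻¹. The teal run falls from 17.1% at 5.00 min to 4.4% at 15.0 min, which reads as a loss rate of 0.136 min⁻¹, faster than that mark. The ochre run, scattered as it is, falls from 2.1% at 15.0 min to 0.6% at 25.0 min and reads 0.125 min⁻¹, a similar rate at a far smaller charge of incoming ligand. Teal, with more incoming ligand than north, is already falling by 15.0 min. The count of turnovers is the loss rate times the time, the number of lifetimes that fit into the run: 24.4, where the opposite outcome asks for about one. So this reckoning commits north to a complex with two exchanged below the scatter of 1 point.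

The forecast reads it alike, "The complex with two exchanged is only a transient", and gives 1% for north. It puts complex with one exchanged in front in west, complex with four exchanged in south and starting complex in north.

West ends with starting complex in front, 28.1% against 21.0% of complex with one exchanged; south ends with complex with four exchanged, north with starting complex.

    starting complex + incoming ligand → leaving ligand + complex with one exchanged (k = 0.686 M⁻¹ min⁻¹)
    complex with one exchanged + incoming ligand → leaving ligand + complex with two exchanged (k = 1.32 M⁻¹ min⁻¹)
    complex with two exchanged + incoming ligand → leaving ligand + complex with three exchanged (k = 1.04 M⁻¹ min⁻¹)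
    complex with three exchanged + incoming ligand → leaving ligand + complex with four exchanged (k = 0.653 M⁻¹ min⁻¹)
    complex with two exchanged → over-reaction product (k = 0.234 min⁻¹)
    2 incoming ligand → homo dimer (k = 0.0304 M⁻¹ min⁻¹)

North ends at 0% of complex with two exchanged, with 24.4 read lifetimes in its time. At 0.0494 h in north that complex passes into over-reaction product 3.2 times as fast as into complex with three exchanged. The neighbour of north with 2.00 equiv of incoming ligand runs the same time, so the count stays 24.4, and it ends at 0% of complex with two exchanged beside 44.7% of over-reaction product.

The readings are calculated for an exercise; the scatter is artificial.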